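The route rests on cutting ring B (the cyclohexanone) at two bonds: the ketone carbon–CH(CH3) bond on the side remote from the ring fusion, and the bond from the neighbouring CH2 to the sp2 ring-fusion carbon. The ring-B ketone and the ring-A unsaturation next to that fusion carbon form the δ,ε-unsaturated-ketone pattern of an oxy-Cope product. One operation therefore makes both bonds: isopropenyl addition to a bicyclo[2.2.2]oct-5-en-2-one, then anionic oxy-Cope rearrangement of the alkoxide, which closes ring B and opens the bicycle into ring A. The bicyclic keto acid precursor comes from 2,6-dimethylphenol by dearomatisation and intramolecular Diels–Alder reaction.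

Key step: step 5

Remark: 5–7 are racemic (the SMILES show the enantiomer carried on after the resolution in step 4), and carbons that are later flattened (the sulfonyl-bearing C2 of 12–16, the ring-B carbinol C7 of 14–26, the side-chain carbinol of 22–26, the exocyclic alkene of 17) are carried as mixtures and written without configuration.

Decalin locants used below: C1 bears the side chain, C2 the acetonyl group, C3 the ring-A methyl, C4a and C8a are the fusion carbons, C6 and C8 bear the ring-B methyls, C7 is the ring-B carbonyl carbon.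

Step 1
Reactants: 1 (E)-3-chloroacrylic acid; 2 sodium 4-methylbenzenesulfinate
Product: 3 (E)-3-(4-methylphenylsulfonyl)acrylic acid
Conditions: p-TolSO2Na, H2O–EtOH, 80 °C
Reagents that add atoms: none
Why: Nucleophilic vinylic substitution (addition–elimination) of chloride by the soft sulfinate sulfur at the β-carbon should give the sulfone with the stable E geometry.

Step 2
Reactants: 4 2,6-dimethylphenol; 3 (E)-3-(4-methylphenylsulfonyl)acrylic acid
Product: 6 racemic keto lactone (1,3-dimethyl-2-oxo-7-tosylbicyclo[2.2.2]oct-5-ene whose O-3 and C8 carboxyl form a γ-lactone anti to C5=C6; sulfonyl syn to C5=C6), via dienone ester 5 (not isolated)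
Conditions: Pb(OAc)4, excess 3, CH2Cl2, 0 → 25 °C; then toluene, 80 °C
Reagents that add atoms: none
Why: Modified Wessely oxidation (ortho-acyloxylation of the phenol by ligand coupling at tetravalent lead) should give dienone 5, whose tethered sulfonylacrylate then closes the bicyclo[2.2.2]octenone by intramolecular Diels–Alder reaction; the three-atom ester tether fixes the regiochemistry and holds the lactone carbonyl on the side of the ketone bridge, and the E alkene places the sulfonyl group syn to the new C5=C6 bridge.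

Step 3
Reactants: 6 racemic keto lactone
Product: 7 racemic 1,3-dimethyl-2-oxo-7-tosylbicyclo[2.2.2]oct-5-ene-8-carboxylic acid (3-methyl and 8-carboxyl anti to C5=C6; 7-sulfonyl syn to C5=C6)
Conditions: SmI2, THF–MeOH, −78 °C; then dilute HCl
Reagents that add atoms: none
Why: Reductive cleavage of the α-acyloxy ketone by SmI2 (two single-electron transfers, expulsion of the carboxylate) gives a samarium enolate that MeOH should protonate from the open face next to C5=C6, the other face being screened by the C8 carboxylate, which leaves the C3 methyl anti to C5=C6 (kinetic protonation).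

Step 4
Reactants: 7 racemic keto acid; 8 1-phenylethylamine (enantiomer giving 10)
Product: 10 enantiopure keto acid (configuration as in the SMILES), via ammonium salt 9 (not isolated)
Conditions: 8 (0.5 equiv), EtOAc–EtOH, crystallisation at 25 °C; then 1 M HCl, EtOAc
Reagents that add atoms: none
Why: Classical resolution by crystallisation of one diastereomeric ammonium carboxylate; the absolute configuration is to be proved by X-ray diffraction of the salt, and the hand of the amine that crystallises with 10 is fixed in a first screen.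

Step 5
Reactants: 10 enantiopure keto acid
Product: 13 cis-fused 3,6,8-trimethyl-7-oxo-2-tosyl-1,2,4a,5,6,7,8,8a-octahydronaphthalene-1-carboxylic acid (H-1 H-4a H-6 H-8 H-8a on one face), via potassium alkoxide 11 (not isolated), via potassium enolate 12 (not isolated)
Conditions: CH2=C(CH3)Li (3.5 equiv, from 2-bromopropene and t-BuLi), THF, −78 °C; then KOt-Bu, 18-crown-6, −78 → 25 °C; then AcOH, THF, −78 °C
Reagents that add atoms: isopropenyllithium, [Li]C(C)=C
Why: The organolithium (two equivalents are spent on the acid and the α-sulfonyl C–H) should add to the ketone from the face next to C5=C6, the other face being blocked by the C3 methyl and the C8 carboxylate, so that the isopropenyl group lies over the etheno bridge; exchange of lithium for crown-complexed potassium then triggers the anionic oxy-Cope ([3,3]-sigmatropic) rearrangement of the 1,5-diene alkoxide, the closest known reaction type being the vinyl addition/oxy-Cope sequence that turns bicyclo[2.2.2]oct-5-en-2-ones into cis-decalins. The bond from the ketone carbon to the methyl-bearing carbon is made in the 1,2-addition, and the bond from the isopropenyl CH2 to C5 of the bicycle (the later fusion carbon C4a) in the sigmatropic shift. Ring B is closed by that shift through a boat-like six-centre transition state enforced by the bicycle, while cleavage of C1–C2 opens the bicycle into ring A with its double bond at C3=C4. C4a is set cis to H-8a because the shift is suprafacial on the etheno bridge from the side of the ketone bridge (this centre is flattened in step 9). C6 is set by axial protonation of the regiodefined enolate on the convex face of the cis-decalin, in the conformer that holds both ring-B methyl groups equatorial. The step needs addition to win over enolisation and a prompt cold quench so that the enolate does not migrate towards C8; the rigid, one-sidedly shielded bicycle secures the facial selectivity.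

Step 6
Reactants: 13 decalin keto acid
Product: 14 1-(hydroxymethyl)-3,6,8-trimethyl-2-tosyl-1,2,4a,5,6,7,8,8a-octahydronaphthalen-7-ol
Conditions: LiAlH4, THF, 0 → 40 °C
Reagents that add atoms: none
Why: Hydride reduction with LiAlH4 should turn the acid into the primary alcohol and the ketone into a secondary alcohol, which masks the ring-B ketone so that its two α-centres cannot epimerise in the basic steps that follow; the carbinol configuration is of no consequence.

Step 7
Reactants: 14 diol sulfone
Product: 15 2-allyl-1-(hydroxymethyl)-3,6,8-trimethyl-2-tosyl-1,2,4a,5,6,7,8,8a-octahydronaphthalen-7-ol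
Conditions: n-BuLi (3.1 equiv), THF–DMPU, −78 °C; then allyl bromide, −78 → −20 °C; then H2O
Reagents that add atoms: allyl bromide, C=CCBr
Why: Alkylation of the α-sulfonyl allyl carbanion (generated beside two lithium alkoxides) with allyl bromide should occur at the sulfonyl-bearing carbon, as is usual for allyl sulfone anions, the lithium alkoxides being far less nucleophilic at −78 °C.

Step 8
Reactants: 15 allyl sulfone
Product: 16 1-[7-hydroxy-1-(hydroxymethyl)-3,6,8-trimethyl-2-tosyl-1,2,4a,5,6,7,8,8a-octahydronaphthalen-2-yl]propan-2-one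
Conditions: PdCl2 (10 mol%), CuCl, O2 (1 atm), DMF–H2O, 25 °C
Reagents that add atoms: water, O
Why: Tsuji–Wacker oxidation (Markovnikov hydroxypalladation of the terminal alkene, β-hydride elimination) should give the methyl ketone and leave the trisubstituted ring alkene untouched.

Step 9
Reactants: 16 β-sulfonyl ketone
Product: 18 1-[7-hydroxy-1-(hydroxymethyl)-3,6,8-trimethyl-1,5,6,7,8,8a-hexahydronaphthalen-2-yl]propan-2-one, via dienone 17 (not isolated)
Conditions: KOt-Bu (excess), t-BuOH–THF, 0 → 25 °C; then inverse quench into AcOH–H2O, −10 °C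
Reagents that add atoms: none
Why: E1cB loss of sulfinate from the β-sulfonyl ketone gives dienone 17, equilibrating base then removes the ε-proton at the fusion carbon C4a to give the linear trienolate, and kinetic α-protonation on inverse quench (deconjugation as practised on steroidal 4,6-dien-3-ones) should give the ring-A diene with the ketone out of conjugation.

Step 10
Reactants: 18 dienyl ketone diol
Product: 20 (E)-3-[7-hydroxy-3,6,8-trimethyl-2-(2-oxopropyl)-1,5,6,7,8,8a-hexahydronaphthalen-1-yl]-2-methylprop-2-enal, via keto aldehyde 19 (not isolated)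
Conditions: [Cu(MeCN)4]OTf (5 mol%), 2,2'-bipyridine, TEMPO, N-methylimidazole, air, MeCN, 25 °C; then Ph3P=C(CH3)CHO, toluene, 80 °C
Reagents that add atoms: 2-(triphenylphosphoranylidene)propanal, CC(C=O)=P(c1ccccc1)(c1ccccc1)c1ccccc1
Why: Copper/nitroxyl aerobic oxidation is selective for the primary alcohol, and the sensitive aldehyde 19 is consumed without isolation in a Wittig reaction with the stabilised ylide, which should give the E trisubstituted enal.

Step 11
Reactants: 20 enal
Product: 21 ethyl (2E,4E)-5-[7-hydroxy-3,6,8-trimethyl-2-(2-oxopropyl)-1,5,6,7,8,8a-hexahydronaphthalen-1-yl]-2,4-dimethylpenta-2,4-dienoate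
Conditions: Ph3P=C(CH3)CO2Et, toluene, 80 °C
Reagents that add atoms: ethyl 2-(triphenylphosphoranylidene)propanoate, CCOC(=O)C(C)=P(c1ccccc1)(c1ccccc1)c1ccccc1
Why: Wittig reaction of the enal with the stabilised ylide should give the 2E,4E dienoate.

Step 12
Reactants: 21 dienoate
Product: 22 (2E,4E)-5-[7-hydroxy-2-(2-hydroxypropyl)-3,6,8-trimethyl-1,5,6,7,8,8a-hexahydronaphthalen-1-yl]-2,4-dimethylpenta-2,4-dien-1-ol
Conditions: i-Bu2AlH (excess), CH2Cl2, −78 °C; then aqueous potassium sodium tartrate
Reagents that add atoms: none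
Why: i-Bu2AlH should reduce the ester to the allylic alcohol by 1,2-reduction and the methyl ketone to a carbinol (carbonyl reduction), which takes the β,γ-unsaturated ketone out of the way of the hydroxide used in step 15.

Step 13
Reactants: 22 dienyl triol
Product: 23 [(2S,3S)-3-{(E)-1-[7-hydroxy-2-(2-hydroxypropyl)-3,6,8-trimethyl-1,5,6,7,8,8a-hexahydronaphthalen-1-yl]prop-1-en-2-yl}-2-methyloxiran-2-yl]methanol
Conditions: Ti(Oi-Pr)4 (cat.), L-(+)-diethyl tartrate, t-BuOOH, 4 Å molecular sieves, CH2Cl2, −25 °C
Reagents that add atoms: tert-butyl hydroperoxide, CC(C)(C)OO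
Why: Sharpless asymmetric epoxidation acts only on the double bond of the allylic alcohol and, with L-(+)-diethyl tartrate, should deliver the oxygen to the face that gives the (2S,3S)-epoxide under reagent control.

Step 14
Reactants: 23 epoxy triol
Product: 25 methyl (E)-3-[(2S,3S)-3-{(E)-1-[7-hydroxy-2-(2-hydroxypropyl)-3,6,8-trimethyl-1,5,6,7,8,8a-hexahydronaphthalen-1-yl]prop-1-en-2-yl}-2-methyloxiran-2-yl]acrylate, via epoxy aldehyde 24 (not isolated)
Conditions: [Cu(MeCN)4]OTf (5 mol%), 2,2'-bipyridine, TEMPO, N-methylimidazole, air, MeCN, 25 °C; then Ph3P=CHCO2Me, 25 °C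
Reagents that add atoms: methyl (triphenylphosphoranylidene)acetate, COC(=O)C=P(c1ccccc1)(c1ccccc1)c1ccccc1
Why: Aerobic copper/nitroxyl oxidation of the primary alcohol gives the non-enolisable epoxy aldehyde 24, which the stabilised ylide should convert in the same flask into the E enoate (Wittig reaction); the conditions are free of acid, so the vinyl epoxide should survive.

Step 15
Reactants: 25 methyl ester
Product: 26 (E)-3-[(2S,3S)-3-{(E)-1-[7-hydroxy-2-(2-hydroxypropyl)-3,6,8-trimethyl-1,5,6,7,8,8a-hexahydronaphthalen-1-yl]prop-1-en-2-yl}-2-methyloxiran-2-yl]acrylic acid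
Conditions: LiOH, THF–MeOH–H2O, 0 → 25 °C; then AcOH to pH 5
Reagents that add atoms: lithium hydroxide, [Li+].[OH-]
Why: Saponification of the methyl ester; no ketone is present at this stage, so no stereocentre can epimerise, and vinyl epoxides tolerate hydroxide.

Step 16
Reactants: 26 dihydroxy acid
Product: 27 target CNP0214881.1
Conditions: Dess–Martin periodinane, pyridine, CH2Cl2, 0 → 25 °C
Reagents that add atoms: none
Why: Dess–Martin oxidation of both secondary alcohols under pyridine-buffered, non-basic conditions should unveil the ring-B ketone and the acetonyl ketone without epimerisation at C6 and C8, without migration of the β,γ-double bond and without opening of the epoxide.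

Compound list

1 | (E)-3-chloroacrylic acid | OC(=O)/C=C/Cl | starting material
2 | sodium 4-methylbenzenesulfinate | Cc1ccc(cc1)S(=O)[O-].[Na+] | starting material
3 | (E)-3-(4-methylphenylsulfonyl)acrylic acid | Cc1ccc(cc1)S(=O)(=O)/C=C/C(=O)O | intermediate
4 | 2,6-dimethylphenol | Cc1cccc(C)c1O | starting material
5 | 1,5-dimethyl-6-oxocyclohexa-2,4-dien-1-yl (E)-3-(4-methylphenylsulfonyl)acrylate, racemic, not isolated | CC1=CC=C[C@@](C)(OC(=O)/C=C/S(=O)(=O)c2ccc(C)cc2)C1=O | intermediate
6 | racemic keto lactone: 1,3-dimethyl-2-oxo-7-tosylbicyclo[2.2.2]oct-5-ene with O-3 and the C8 carboxyl joined as γ-lactone anti to C5=C6, sulfonyl syn to C5=C6 | C[C@@]12C(=O)[C@]3(C)OC(=O)[C@@H]([C@@H]3C=C1)[C@H]2S(=O)(=O)c1ccc(C)cc1 | intermediate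
7 | racemic 1,3-dimethyl-2-oxo-7-tosylbicyclo[2.2.2]oct-5-ene-8-carboxylic acid (3-methyl and 8-carboxyl anti to C5=C6, 7-sulfonyl syn) | C[C@@]12C(=O)[C@H](C)[C@@H](C=C1)[C@H](C(=O)O)[C@H]2S(=O)(=O)c1ccc(C)cc1 | intermediate
8 | 1-phenylethylamine (one enantiomer, written without configuration here and in 9) | CC(N)c1ccccc1 | starting material
9 | 1-phenylethylammonium salt of 10, crystallised and cleaved in the same step | C[C@@]12C(=O)[C@H](C)[C@@H](C=C1)[C@H](C(=O)[O-])[C@H]2S(=O)(=O)c1ccc(C)cc1.CC([NH3+])c1ccccc1 | intermediate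
10 | enantiopure keto acid (same constitution and relative configuration as 7) | C[C@@]12C(=O)[C@H](C)[C@@H](C=C1)[C@H](C(=O)[O-])[C@H]2S(=O)(=O)c1ccc(C)cc1.[H+] | intermediate
11 | tertiary alkoxide from isopropenyl addition (isopropenyl syn to C5=C6), shown as dipotassium salt, not isolated | C[C@@]12[C@@]([O-])(C(C)=C)[C@H](C)[C@@H](C=C1)[C@H](C(=O)[O-])[C@H]2S(=O)(=O)c1ccc(C)cc1.[K+].[K+] | intermediate
12 | cis-decalin enolate (C6=C7 enolate), shown as dipotassium salt, not isolated | Cc1ccc(cc1)S(=O)(=O)C1C(C)=C[C@@H]2CC(C)=C([O-])[C@H](C)[C@@H]2[C@@H]1C(=O)[O-].[K+].[K+] | intermediate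
13 | cis-fused 3,6,8-trimethyl-7-oxo-2-tosyl-1,2,4a,5,6,7,8,8a-octahydronaphthalene-1-carboxylic acid; H-1, H-4a, H-6, H-8, H-8a on one face | Cc1ccc(cc1)S(=O)(=O)C1C(C)=C[C@@H]2C[C@H](C)C(=O)[C@H](C)[C@@H]2[C@@H]1C(=O)O | intermediate
14 | 1-(hydroxymethyl)-3,6,8-trimethyl-2-tosyl-1,2,4a,5,6,7,8,8a-octahydronaphthalen-7-ol | Cc1ccc(cc1)S(=O)(=O)C1C(C)=C[C@@H]2C[C@H](C)C(O)[C@H](C)[C@@H]2[C@@H]1CO | intermediate
15 | 2-allyl-1-(hydroxymethyl)-3,6,8-trimethyl-2-tosyl-1,2,4a,5,6,7,8,8a-octahydronaphthalen-7-ol | Cc1ccc(cc1)S(=O)(=O)C1(CC=C)C(C)=C[C@@H]2C[C@H](C)C(O)[C@H](C)[C@@H]2[C@@H]1CO | intermediate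
16 | 1-[7-hydroxy-1-(hydroxymethyl)-3,6,8-trimethyl-2-tosyl-1,2,4a,5,6,7,8,8a-octahydronaphthalen-2-yl]propan-2-one | Cc1ccc(cc1)S(=O)(=O)C1(CC(C)=O)C(C)=C[C@@H]2C[C@H](C)C(O)[C@H](C)[C@@H]2[C@@H]1CO | intermediate
17 | 1-[7-hydroxy-1-(hydroxymethyl)-3,6,8-trimethyl-4a,5,6,7,8,8a-hexahydronaphthalen-2(1H)-ylidene]propan-2-one, not isolated | CC(=O)C=C1C(C)=C[C@@H]2C[C@H](C)C(O)[C@H](C)[C@@H]2[C@@H]1CO | intermediate
18 | 1-[7-hydroxy-1-(hydroxymethyl)-3,6,8-trimethyl-1,5,6,7,8,8a-hexahydronaphthalen-2-yl]propan-2-one; H-1, H-6, H-8, H-8a on one face | CC(=O)CC1=C(C)C=C2C[C@H](C)C(O)[C@H](C)[C@@H]2[C@@H]1CO | intermediate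
19 | 7-hydroxy-3,6,8-trimethyl-2-(2-oxopropyl)-1,5,6,7,8,8a-hexahydronaphthalene-1-carbaldehyde, not isolated | CC(=O)CC1=C(C)C=C2C[C@H](C)C(O)[C@H](C)[C@@H]2[C@@H]1C=O | intermediate
20 | (E)-3-[7-hydroxy-3,6,8-trimethyl-2-(2-oxopropyl)-1,5,6,7,8,8a-hexahydronaphthalen-1-yl]-2-methylprop-2-enal | CC(=O)CC1=C(C)C=C2C[C@H](C)C(O)[C@H](C)[C@@H]2[C@@H]1/C=C(\C)C=O | intermediate
21 | ethyl (2E,4E)-5-[7-hydroxy-3,6,8-trimethyl-2-(2-oxopropyl)-1,5,6,7,8,8a-hexahydronaphthalen-1-yl]-2,4-dimethylpenta-2,4-dienoate | CC(=O)CC1=C(C)C=C2C[C@H](C)C(O)[C@H](C)[C@@H]2[C@@H]1/C=C(\C)/C=C(\C)C(=O)OCC | intermediate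
22 | (2E,4E)-5-[7-hydroxy-2-(2-hydroxypropyl)-3,6,8-trimethyl-1,5,6,7,8,8a-hexahydronaphthalen-1-yl]-2,4-dimethylpenta-2,4-dien-1-ol | CC(O)CC1=C(C)C=C2C[C@H](C)C(O)[C@H](C)[C@@H]2[C@@H]1/C=C(\C)/C=C(\C)CO | intermediate
23 | (2S,3S)-epoxy alcohol from 22 (epoxide on the former C2=C3 alkene of the dienol) | CC(O)CC1=C(C)C=C2C[C@H](C)C(O)[C@H](C)[C@@H]2[C@@H]1/C=C(\C)[C@@H]1O[C@@]1(C)CO | intermediate
24 | epoxy aldehyde from 23 (same spatial arrangement), not isolated | CC(O)CC1=C(C)C=C2C[C@H](C)C(O)[C@H](C)[C@@H]2[C@@H]1/C=C(\C)[C@@H]1O[C@@]1(C)C=O | intermediate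
25 | methyl (E)-acrylate of the (2S,3S)-epoxide with both carbinols free | CC(O)CC1=C(C)C=C2C[C@H](C)C(O)[C@H](C)[C@@H]2[C@@H]1/C=C(\C)[C@@H]1O[C@@]1(C)/C=C/C(=O)OC | intermediate
26 | dihydroxy acid corresponding to 25 | CC(O)CC1=C(C)C=C2C[C@H](C)C(O)[C@H](C)[C@@H]2[C@@H]1/C=C(\C)[C@@H]1O[C@@]1(C)/C=C/C(=O)O | intermediate
27 | CNP0214881.1 | CC(=O)CC1=C(C)C=C2C[C@H](C)C(=O)[C@H](C)[C@@H]2[C@@H]1/C=C(\C)[C@@H]1O[C@@]1(C)/C=C/C(=O)O | target

Total step count: 16. Longest linear sequence: 16 steps (the route is fully linear).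

Steps most likely to fail

Step 9. The enolisation may lose its regiocontrol: deprotonation at C1 instead of C4a (cross-conjugated dienolate, loss of the C1 configuration), protonation of the trienolate away from the α-carbon, or conjugate addition of the primary alkoxide. The fallback sets out from 14 and comes back at 18. Silylation (t-BuMe2SiCl, imidazole, DMF) gives the bis-silyl ether F2. Deprotonation with n-BuLi and oxidation of the sulfonyl carbanion with Me3SiOOSiMe3 (oxidative desulfonylation) gives the enone F3. Tf2O and 2,6-di-tert-butyl-4-methylpyridine convert it into the linear dienyl triflate F4 through γ-deprotonation at C4a. Coupling with Bu3SnCH2COCH3 under Pd(PPh3)4 and LiCl gives the acetonyl diene F5, and HF·pyridine removes both silyl groups to return 18.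

Step 5. Enolisation of the hindered ketone by the organolithium, or incomplete exchange of lithium for potassium, may leave the alkoxide unrearranged and open to fragmentation; slow quenching may let the enolate migrate. The fallback sets out from 10 and comes back at 13. Addition of the organocerium reagent made from CH2=C(CH3)MgBr and CeCl3 in THF at −78 °C gives, after aqueous work-up, the tertiary allylic alcohol F1. KH and 18-crown-6 in THF at 25 °C then generate the potassium alkoxide directly and effect the oxy-Cope rearrangement, and quenching into AcOH at −78 °C returns 13.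

Step 10. Epimerisation or double-bond migration of the α-branched β,γ-unsaturated aldehyde, or its aldol closure onto the methyl ketone, may compete during the hot Wittig reaction. The fallback sets out from 18 and comes back at 22. The aerobic oxidation is run in the presence of Ph3P=C(CH3)CO2Et at 25 °C, so that the aldehyde is trapped as it forms, giving the enoate F6. i-Bu2AlH reduces ester and ketone to the allylic triol F7. MnO2 oxidises only the allylic alcohol to the hydroxy enal F8. Ph3P=C(CH3)CO2Et gives the hydroxy dienoate F9, and i-Bu2AlH returns 22.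

Further compounds
F1 | step 5 | 2-isopropenyl-2-hydroxy-1,3-dimethyl-7-tosylbicyclo[2.2.2]oct-5-ene-8-carboxylic acid (isopropenyl syn to C5=C6) | C[C@@]12[C@@](O)(C(C)=C)[C@H](C)[C@@H](C=C1)[C@H](C(=O)O)[C@H]2S(=O)(=O)c1ccc(C)cc1
F2 | step 9 | bis(tert-butyldimethylsilyl) ether of 14 | Cc1ccc(cc1)S(=O)(=O)C1C(C)=C[C@@H]2C[C@H](C)C(O[Si](C)(C)C(C)(C)C)[C@H](C)[C@@H]2[C@@H]1CO[Si](C)(C)C(C)(C)C
F3 | step 9 | silylated ring-A enone (3-methyl-2-oxo-1,2,4a,5,6,7,8,8a-octahydronaphthalene) | O=C1C(C)=C[C@@H]2C[C@H](C)C(O[Si](C)(C)C(C)(C)C)[C@H](C)[C@@H]2[C@@H]1CO[Si](C)(C)C(C)(C)C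
F4 | step 9 | silylated ring-A dienyl triflate | FC(F)(F)S(=O)(=O)OC1=C(C)C=C2C[C@H](C)C(O[Si](C)(C)C(C)(C)C)[C@H](C)[C@@H]2[C@@H]1CO[Si](C)(C)C(C)(C)C
F5 | step 9 | bis(tert-butyldimethylsilyl) ether of 18 | CC(=O)CC1=C(C)C=C2C[C@H](C)C(O[Si](C)(C)C(C)(C)C)[C@H](C)[C@@H]2[C@@H]1CO[Si](C)(C)C(C)(C)C
F6 | step 10 | ethyl (E)-3-[7-hydroxy-3,6,8-trimethyl-2-(2-oxopropyl)-1,5,6,7,8,8a-hexahydronaphthalen-1-yl]-2-methylacrylate | CC(=O)CC1=C(C)C=C2C[C@H](C)C(O)[C@H](C)[C@@H]2[C@@H]1/C=C(\C)C(=O)OCC
F7 | step 10 | (E)-3-[7-hydroxy-2-(2-hydroxypropyl)-3,6,8-trimethyl-1,5,6,7,8,8a-hexahydronaphthalen-1-yl]-2-methylprop-2-en-1-ol | CC(O)CC1=C(C)C=C2C[C@H](C)C(O)[C@H](C)[C@@H]2[C@@H]1/C=C(\C)CO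
F8 | step 10 | (E)-3-[7-hydroxy-2-(2-hydroxypropyl)-3,6,8-trimethyl-1,5,6,7,8,8a-hexahydronaphthalen-1-yl]-2-methylprop-2-enal | CC(O)CC1=C(C)C=C2C[C@H](C)C(O)[C@H](C)[C@@H]2[C@@H]1/C=C(\C)C=O
F9 | step 10 | ethyl (2E,4E)-5-[7-hydroxy-2-(2-hydroxypropyl)-3,6,8-trimethyl-1,5,6,7,8,8a-hexahydronaphthalen-1-yl]-2,4-dimethylpenta-2,4-dienoate | CC(O)CC1=C(C)C=C2C[C@H](C)C(O)[C@H](C)[C@@H]2[C@@H]1/C=C(\C)/C=C(\C)C(=O)OCC
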